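## The problem

Compound 20 joins two benzofuran-type units through one aryl–heteroaryl bond, C5–C2'. The first unit is a trans-2-aryl-3-hydroxymethyl-7-methoxy-2,3-dihydrobenzofuran (benzene ring A, dihydrofuran ring B, guaiacyl ring C on C2). The second is a 7'-methoxy-5'-(3-hydroxypropyl)benzofuran (benzene ring D, furan ring E). The only stereocentres are C2 (S) and C3 (R), adjacent and trans. Trans is the more stable arrangement, so C2 can correct C3 whenever C3 carries an acidifying group, but the absolute configuration must come from a catalyst or auxiliary because nothing else in the molecule is chiral. The free phenol of ring C is para to the benzylic C2–O1 bond, so strong base, acid or oxidants can open ring B through a quinone methide and put C2 at risk. The electron-rich rings, the benzylic ether and the benzofuran also argue against hydrogenolysis and hot basic steps late in the route. Ring D with its oxygen, methoxy group and side chain maps onto dihydroconiferyl alcohol and lacks only C2' and C3'. The feature that opens the key step is that C2 carries O1 and an aryl ring while C3 carries ring A and a one-carbon branch. The C2–C3 bond is therefore the union of an aryldiazoacetate carbon with the methylene of an ortho 4-oxygenated benzyl ether, whose C–H bond is activated by the ether oxygen and the aryl ring and lies 1,5 to the carbenoid carbon.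

## Retrosynthesis

Ring E. In 20 the bonds O1'–C2' and C3'–C3a' are cut, giving the terminal arylalkyne 16 and the ortho-iodophenol 18, with the diarylalkyne 19 as the link between them. The neighbouring cut, C5–C2' alone, needs a finished benzofuran made over several steps and all hydroxyl groups masked for a metalation or a hot carbonate-mediated arylation. The annulative cut takes C2' and C3' from an acetylene, needs one step to reach 18, and tolerates free hydroxyl groups. The forward reaction must couple and then close ring E (5-endo-dig) in one flask under amine base, which leaves C2 and C3 untouched.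

The alkyne. Cutting C5–C(sp) leads from 16 through the silyl-capped alkyne 15 to the aryl bromide 14. Bromine is the placeholder because it comes with the commercial aldehyde 4, is inert to carbenoid and hydride, and reacts only with palladium. The forward step is a Sonogashira coupling on an electron-rich bromide followed by loss of the silyl cap.

Oxidation level. No skeletal bond is cut between 14 and 13. The hydroxymethyl group is traced to the C3 ester and the phenol to its pivalate, so one hydride step both removes the auxiliary and frees the phenol. The ester 13 is preferred over other C3 groups because it is exactly what the ring-forming step delivers.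

The key cut, C2–C3. Opening ring B of 13 at C2–C3 gives the aryldiazoacetate 12. Cutting O1–C2 or C3–C3a instead would demand an acyclic precursor with one or both stereocentres already in place. In 12 neither stereocentre exists and the only chirality is a lactate-derived ester. The forward reaction must form the bond, close ring B and set C2 and C3, trans and in one enantiomeric series.

The diazo ester. The diazo group of 12 is traced to the arylacetate 11, and the ester C–O bond of 11 is cut to give the acid 8 and the lactamide 10. The amide bond of 10 is cut to give ethyl (S)-lactate 9.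

The arylacetic acid. The bond between the benzylic carbon and the carboxyl carbon of 8 is cut, by way of aldehyde 7 and enol ether 6, back to the benzaldehyde 5. The cyanide-and-hydrolysis alternative is rejected because hydroxide would remove the pivalate. The forward steps must add one carbon without strong aqueous base.

The benzyl ether. The O–CH2 bond of 5 is cut to the phenol 4 and the benzylic alcohol 3, which comes from vanillin 1 through its pivalate 2. The forward reaction is an etherification under neutral conditions.

The iodophenol. The C–I bond of 18 is cut to give dihydroconiferyl alcohol 17. The forward iodination must go ortho to the hydroxyl group, the only free ortho position.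

## Roads not taken

Alternative 1: gold-catalysed furan-yne phenol synthesis. The cut removes ring A itself (C3a–C7a and C6–C7) together with ring B. In the forward step (Ph3P)AuNTf2 would isomerise the furan-tethered ethynyl ether A2 to the 7-hydroxy tris-silyl ether A1.
- Merits: rings A and B form in one atom-economical isomerisation, the benzofuran half is already in place, and no halogen handle or late cross-coupling is needed. In convergence it is better than the chosen plan.
- Weak points: neither stereocentre is made in the key step, so both must be built into A2 in the anti relation. A secondary benzylic ethynyl ether is hard to prepare and prone to hydration or loss of ketene. Cationic gold can ionise the benzylic C–O bond and scramble C2. The new 7-hydroxyl group must then be methylated in the presence of a phenolic silyl ether before deprotection.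
- Comparison: the chosen plan is less convergent, but it creates both stereocentres in the ring-forming step from a precursor without them.

Alternative 2: (4+1) annulation. The cut removes O1–C2 and C2–C3. In the forward step the ylide from the chiral benzylsulfonium salt A5 (the enantiomer that delivers the drawn configuration) and K2CO3 would add to the nitrovinylphenol A4, and the phenoxide would then displace the sulfide to give the trans nitromethyl compound A3.
- Merits: A4 is one condensation away from 4, the ring-A phenol needs no protection, there is no diazo compound or precious metal, and the annulation is inherently trans. The core is reached in fewer steps than 13, by roughly two to three.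
- Weak points: the nitromethyl group must be converted to hydroxymethyl through a C3 aldehyde that is α-benzylic and β to the O1 leaving group, so it is prone to elimination and aromatisation. Absolute control rests on a stoichiometric chiral sulfide bearing an electron-rich, ionisable benzyl group.
- Comparison: against the shorter approach, the chosen plan delivers C3 at the carboxyl level, so one hydride step gives 14 and removes the pivalate, and its chirality comes from a catalyst with close precedent on this substrate class.

Alternative 3: anodic decarboxylation and cyclisation. The cut removes O1–C2. Constant-current oxidation of the carboxylate of the hydroxy acid A7 at a graphite anode in methanol would expel CO2 from the future C2, leaving a benzylic cation stabilised by the para oxygen. The ortho phenol would add to it and give A6, which is the same structure as 14.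
- Merits: no phenol protection, no diazo compound, no metal, and C2 is set from C3 alone, so only one stereocentre has to be made beforehand. In these respects it is better than the chosen plan, and it would join the route before step 12.
- Weak points: that one centre still needs an enantioselective synthesis of a 2,3-diaryl-4-hydroxybutanoic acid, which exists as its lactone. Both guaiacyl phenols and the product are oxidised at potentials no higher than the substrate, so over-oxidation and phenol coupling compete. Methanol also competes with the phenol for the cation.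
- Comparison: the chosen plan needs protecting groups and more steps, but it sets both centres in one catalytic step and avoids oxidising conditions on free guaiacols.

Key step: step 10

Assumption: the (S)-lactamide ester with one enantiomer of Rh2(DOSP)4 is taken as the matched pair leading to the (2S,3S)-trans ester 13; if it delivers the antipodal core, (R)-lactate and the catalyst matched to it are used instead and nothing else changes.

## Route

Step 1
Reactants: 1 vanillin
Product: 2 4-formyl-2-methoxyphenyl pivalate
Conditions: pivaloyl chloride, Et3N, DMAP (cat.), CH2Cl2, 0 °C to rt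
Reagents that add atoms: pivaloyl chloride, CC(C)(C)C(=O)Cl
Why: Acylation of the phenol is routine; the hindered pivalate should resist the later ylide, amine and amidine bases and is removed by LiAlH4 in step 11.

Step 2
Reactants: 2 4-formyl-2-methoxyphenyl pivalate
Product: 3 4-(hydroxymethyl)-2-methoxyphenyl pivalate
Conditions: NaBH4, THF/EtOH, −10 to 0 °C
Reagents that add atoms: none
Why: Chemoselective borohydride reduction of an aromatic aldehyde; the tert-butyl-substituted ester is too hindered to be reduced or transesterified at this temperature.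

Step 3
Reactants: 3 4-(hydroxymethyl)-2-methoxyphenyl pivalate; 4 5-bromo-o-vanillin
Product: 5 4-[(4-bromo-2-formyl-6-methoxyphenoxy)methyl]-2-methoxyphenyl pivalate
Conditions: PPh3, DIAD, THF, 0 °C to rt
Reagents that add atoms: none
Why: Mitsunobu etherification: the acidic phenol of 4 protonates the betaine and its phenoxide displaces the benzylic oxyphosphonium ion of 3 in an SN2 step, with no base present that could move the pivalate.

Step 4
Reactants: 5 4-[(4-bromo-2-formyl-6-methoxyphenoxy)methyl]-2-methoxyphenyl pivalate
Product: 6 4-{[4-bromo-2-methoxy-6-(2-methoxyethenyl)phenoxy]methyl}-2-methoxyphenyl pivalate (E/Z mixture)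
Conditions: MeOCH2PPh3Cl, NaN(SiMe3)2, THF, 0 °C; then 5, −78 to 0 °C
Reagents that add atoms: (methoxymethyl)triphenylphosphonium chloride, COC[P+](c1ccccc1)(c1ccccc1)c1ccccc1.[Cl-]
Why: Wittig methoxymethylenation; the non-stabilised ylide should add to the aldehyde much faster than to the hindered aryl ester, and both alkene isomers converge on 7.

Step 5
Reactants: 6 4-{[4-bromo-2-methoxy-6-(2-methoxyethenyl)phenoxy]methyl}-2-methoxyphenyl pivalate
Product: 7 4-{[4-bromo-2-methoxy-6-(2-oxoethyl)phenoxy]methyl}-2-methoxyphenyl pivalate
Conditions: 2 M aq. HCl, THF, 40 °C; crude product used at once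
Reagents that add atoms: water, O
Why: Acid-catalysed enol ether hydrolysis (C-protonation, hemiacetal, loss of methanol); the pivalate, the aryl bromide and the benzyl aryl ether should withstand dilute acid.

Step 6
Reactants: 7 4-{[4-bromo-2-methoxy-6-(2-oxoethyl)phenoxy]methyl}-2-methoxyphenyl pivalate
Product: 8 2-[5-bromo-3-methoxy-2-(3-methoxy-4-pivaloyloxybenzyloxy)phenyl]acetic acid
Conditions: NaClO2, NaH2PO4, 2-methyl-2-butene, t-BuOH/H2O, 0 °C to rt
Reagents that add atoms: sodium chlorite, [Na+].[O-]Cl=O
Why: Pinnick oxidation under buffered, weakly acidic conditions spares the pivalate; the alkene scavenger removes HOCl before it can chlorinate the electron-rich rings.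

Step 7
Reactants: 9 ethyl (S)-lactate
Product: 10 (S)-2-hydroxy-1-(pyrrolidin-1-yl)propan-1-one
Conditions: pyrrolidine (neat), rt to 40 °C
Reagents that add atoms: pyrrolidine, C1CCNC1
Why: Aminolysis of an α-hydroxy ester by a secondary amine; the stereocentre is untouched because no bond to it is broken.

Step 8
Reactants: 8 2-[5-bromo-3-methoxy-2-(3-methoxy-4-pivaloyloxybenzyloxy)phenyl]acetic acid; 10 (S)-2-hydroxy-1-(pyrrolidin-1-yl)propan-1-one
Product: 11 (S)-1-oxo-1-(pyrrolidin-1-yl)propan-2-yl 2-[5-bromo-3-methoxy-2-(3-methoxy-4-pivaloyloxybenzyloxy)phenyl]acetate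
Conditions: DCC, DMAP (cat.), CH2Cl2, 0 °C to rt
Reagents that add atoms: none
Why: Steglich esterification of an arylacetic acid with a secondary alcohol; the lactate C–O bond is not broken, so its configuration is kept.

Step 9
Reactants: 11 (S)-1-oxo-1-(pyrrolidin-1-yl)propan-2-yl 2-[5-bromo-3-methoxy-2-(3-methoxy-4-pivaloyloxybenzyloxy)phenyl]acetate
Product: 12 (S)-1-oxo-1-(pyrrolidin-1-yl)propan-2-yl 2-diazo-2-[5-bromo-3-methoxy-2-(3-methoxy-4-pivaloyloxybenzyloxy)phenyl]acetate
Conditions: 4-acetamidobenzenesulfonyl azide, DBU, MeCN, 0 °C to rt
Reagents that add atoms: 4-acetamidobenzenesulfonyl azide, CC(=O)Nc1ccc(cc1)S(=O)(=O)N=[N+]=[N-]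
Why: Regitz diazo transfer: DBU deprotonates the benzylic α-carbon and the enolate takes N2 from the sulfonyl azide; the pivalate and the auxiliary stereocentre should be stable to the amidine at this temperature.

Step 10
Reactants: 12 (S)-1-oxo-1-(pyrrolidin-1-yl)propan-2-yl 2-diazo-2-[5-bromo-3-methoxy-2-(3-methoxy-4-pivaloyloxybenzyloxy)phenyl]acetate
Product: 13 (S)-1-oxo-1-(pyrrolidin-1-yl)propan-2-yl (2S,3S)-5-bromo-7-methoxy-2-(3-methoxy-4-pivaloyloxyphenyl)-2,3-dihydrobenzofuran-3-carboxylate
Conditions: Rh2(DOSP)4 (1 mol%, the enantiomer found by trial to give (2S,3S)-13), CH2Cl2, rt, slow addition of 12 under Ar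
Reagents that add atoms: none
Why: Rh2(DOSP)4 expels N2 from 12 and gives a donor–acceptor carbenoid of divalent rhodium, whose electrophilic carbon takes up the benzylic C–H bond of the ortho ether in a concerted, asynchronous three-centre transition state with hydride-transfer character, forming C2–C3 and releasing the catalyst. The closest known reaction type is the dirhodium tetracarboxylate-catalysed intramolecular C–H insertion of ortho-benzyloxy aryldiazoacetates to 2-aryl-2,3-dihydrobenzofuran-3-carboxylates, including the variant with a lactamide ester auxiliary. Ring B closes as a 1,5-insertion: the carbenoid carbon and the methylene carbon are joined across the three-atom tether C3a–C7a–O1, so only the five-membered ring is within reach. C2 is set by which of the two diastereotopic benzylic hydrogens is engaged, and this is decided by the chiral pocket of the four prolinate ligands. C3 is set by the face of the carbenoid carbon that bonds to C2; the (S)-lactamide ester, as the matched partner of the catalyst, should orient the ester so that aryl and carboxyl end up trans. The step needs asymmetric induction, trans diastereoselectivity and chemoselectivity for insertion over cyclopropanation of the electron-rich rings or carbene dimerisation. The ether oxygen and the 4-acyloxy-3-methoxyphenyl ring make the target C–H bond the most hydridic one and the donor aryl group tempers the carbenoid, while bromine and the pivalate are inert. Any cis ester is the less stable C3 epimer and can be converted to 13 with base.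

Step 11
Reactants: 13 (S)-1-oxo-1-(pyrrolidin-1-yl)propan-2-yl (2S,3S)-5-bromo-7-methoxy-2-(3-methoxy-4-pivaloyloxyphenyl)-2,3-dihydrobenzofuran-3-carboxylate
Product: 14 4-[(2S,3R)-5-bromo-3-(hydroxymethyl)-7-methoxy-2,3-dihydrobenzofuran-2-yl]-2-methoxyphenol
Conditions: LiAlH4, THF, −10 to 0 °C; work-up with aq. potassium sodium tartrate (KNaC4H4O6)
Reagents that add atoms: none
Why: Hydride reduction converts the C3 ester to the hydroxymethyl group and cleaves the aryl pivalate in the same operation, releasing 10; at 0 °C the aryl bromide and ring B should be left alone, and C3 keeps its trans configuration (the descriptor changes to R only through the priority rules).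

Step 12
Reactants: 14 4-[(2S,3R)-5-bromo-3-(hydroxymethyl)-7-methoxy-2,3-dihydrobenzofuran-2-yl]-2-methoxyphenol
Product: 15 4-[(2S,3R)-3-(hydroxymethyl)-7-methoxy-5-[(trimethylsilyl)ethynyl]-2,3-dihydrobenzofuran-2-yl]-2-methoxyphenol
Conditions: ethynyltrimethylsilane, PdCl2(PhCN)2 (3 mol%), P(t-Bu)3·HBF4 (6 mol%), CuI (2 mol%), i-Pr2NH, dioxane, rt to 45 °C
Reagents that add atoms: ethynyltrimethylsilane, C#C[Si](C)(C)C
Why: Sonogashira coupling; the bulky trialkylphosphine on zerovalent palladium allows oxidative addition to the electron-rich C–Br bond near room temperature, mild enough for the free phenol and both stereocentres.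

Step 13
Reactants: 15 4-[(2S,3R)-3-(hydroxymethyl)-7-methoxy-5-[(trimethylsilyl)ethynyl]-2,3-dihydrobenzofuran-2-yl]-2-methoxyphenol
Product: 16 4-[(2S,3R)-5-ethynyl-3-(hydroxymethyl)-7-methoxy-2,3-dihydrobenzofuran-2-yl]-2-methoxyphenol
Conditions: K2CO3 (0.3 equiv), MeOH/THF, rt
Reagents that add atoms: none
Why: Methanolysis of the alkynyl C–Si bond with catalytic carbonate at room temperature, too mild to open ring B through the phenoxide.

Step 14
Reactants: 17 dihydroconiferyl alcohol
Product: 18 4-(3-hydroxypropyl)-2-iodo-6-methoxyphenol
Conditions: I2, NaHCO3, THF/H2O, 0 °C to rt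
Reagents that add atoms: iodine, II
Why: Electrophilic iodination through the phenoxide; the only free position ortho to the hydroxyl group is attacked, and phenoxide control overrides the methoxy group.

Step 15
Reactants: 16 4-[(2S,3R)-5-ethynyl-3-(hydroxymethyl)-7-methoxy-2,3-dihydrobenzofuran-2-yl]-2-methoxyphenol; 18 4-(3-hydroxypropyl)-2-iodo-6-methoxyphenol
Product: 20 4-[(2S,3R)-3-(hydroxymethyl)-5-[5-(3-hydroxypropyl)-7-methoxybenzofuran-2-yl]-7-methoxy-2,3-dihydrobenzofuran-2-yl]-2-methoxyphenol (CNP0308311.1), via diarylalkyne phenol 19 (not isolated)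
Conditions: PdCl2(PPh3)2 (5 mol%), CuI (10 mol%), Et3N, DMF, rt to 70 °C, Ar
Reagents that add atoms: none
Why: Sonogashira coupling of the aryl iodide with the terminal alkyne gives the ortho-alkynylphenol 19, whose metal-activated triple bond is attacked by the neighbouring phenol in a 5-endo-dig hydroalkoxylation that closes ring E; this is the established route to 2-aryl-7-methoxybenzofurans, and the stereocentres are remote and untouched.

## Compound list

1 | vanillin | COc1cc(C=O)ccc1O | starting material
2 | 4-formyl-2-methoxyphenyl pivalate | COc1cc(C=O)ccc1OC(=O)C(C)(C)C | intermediate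
3 | 4-(hydroxymethyl)-2-methoxyphenyl pivalate | COc1cc(CO)ccc1OC(=O)C(C)(C)C | intermediate
4 | 5-bromo-o-vanillin (5-bromo-2-hydroxy-3-methoxybenzaldehyde) | COc1cc(Br)cc(C=O)c1O | starting material
5 | 4-[(4-bromo-2-formyl-6-methoxyphenoxy)methyl]-2-methoxyphenyl pivalate | COc1cc(Br)cc(C=O)c1OCc1ccc(OC(=O)C(C)(C)C)c(OC)c1 | intermediate
6 | 4-{[4-bromo-2-methoxy-6-(2-methoxyethenyl)phenoxy]methyl}-2-methoxyphenyl pivalate (E/Z mixture) | COC=Cc1cc(Br)cc(OC)c1OCc1ccc(OC(=O)C(C)(C)C)c(OC)c1 | intermediate
7 | 4-{[4-bromo-2-methoxy-6-(2-oxoethyl)phenoxy]methyl}-2-methoxyphenyl pivalate | O=CCc1cc(Br)cc(OC)c1OCc1ccc(OC(=O)C(C)(C)C)c(OC)c1 | intermediate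
8 | 2-[5-bromo-3-methoxy-2-(3-methoxy-4-pivaloyloxybenzyloxy)phenyl]acetic acid | OC(=O)Cc1cc(Br)cc(OC)c1OCc1ccc(OC(=O)C(C)(C)C)c(OC)c1 | intermediate
9 | ethyl (S)-lactate | C[C@H](O)C(=O)OCC | starting material
10 | (S)-2-hydroxy-1-(pyrrolidin-1-yl)propan-1-one | C[C@H](O)C(=O)N1CCCC1 | intermediate
11 | (S)-1-oxo-1-(pyrrolidin-1-yl)propan-2-yl 2-[5-bromo-3-methoxy-2-(3-methoxy-4-pivaloyloxybenzyloxy)phenyl]acetate | C[C@H](OC(=O)Cc1cc(Br)cc(OC)c1OCc1ccc(OC(=O)C(C)(C)C)c(OC)c1)C(=O)N1CCCC1 | intermediate
12 | (S)-1-oxo-1-(pyrrolidin-1-yl)propan-2-yl 2-diazo-2-[5-bromo-3-methoxy-2-(3-methoxy-4-pivaloyloxybenzyloxy)phenyl]acetate | C[C@H](OC(=O)C(=[N+]=[N-])c1cc(Br)cc(OC)c1OCc1ccc(OC(=O)C(C)(C)C)c(OC)c1)C(=O)N1CCCC1 | intermediate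
13 | (S)-1-oxo-1-(pyrrolidin-1-yl)propan-2-yl (2S,3S)-5-bromo-7-methoxy-2-(3-methoxy-4-pivaloyloxyphenyl)-2,3-dihydrobenzofuran-3-carboxylate (trans) | COc1cc([C@H]2Oc3c(OC)cc(Br)cc3[C@@H]2C(=O)O[C@@H](C)C(=O)N4CCCC4)ccc1OC(=O)C(C)(C)C | intermediate
14 | 4-[(2S,3R)-5-bromo-3-(hydroxymethyl)-7-methoxy-2,3-dihydrobenzofuran-2-yl]-2-methoxyphenol (trans) | COc1cc([C@H]2Oc3c(OC)cc(Br)cc3[C@@H]2CO)ccc1O | intermediate
15 | 4-[(2S,3R)-3-(hydroxymethyl)-7-methoxy-5-[(trimethylsilyl)ethynyl]-2,3-dihydrobenzofuran-2-yl]-2-methoxyphenol | COc1cc([C@H]2Oc3c(OC)cc(C#C[Si](C)(C)C)cc3[C@@H]2CO)ccc1O | intermediate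
16 | 4-[(2S,3R)-5-ethynyl-3-(hydroxymethyl)-7-methoxy-2,3-dihydrobenzofuran-2-yl]-2-methoxyphenol | COc1cc([C@H]2Oc3c(OC)cc(C#C)cc3[C@@H]2CO)ccc1O | intermediate
17 | dihydroconiferyl alcohol (4-(3-hydroxypropyl)-2-methoxyphenol) | COc1cc(CCCO)ccc1O | starting material
18 | 4-(3-hydroxypropyl)-2-iodo-6-methoxyphenol | COc1cc(CCCO)cc(I)c1O | intermediate
19 | 2-{[(2S,3R)-2-(4-hydroxy-3-methoxyphenyl)-3-(hydroxymethyl)-7-methoxy-2,3-dihydrobenzofuran-5-yl]ethynyl}-4-(3-hydroxypropyl)-6-methoxyphenol (not isolated) | COc1cc([C@H]2Oc3c(OC)cc(C#Cc4cc(CCCO)cc(OC)c4O)cc3[C@@H]2CO)ccc1O | intermediate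
20 | 4-[(2S,3R)-3-(hydroxymethyl)-5-[5-(3-hydroxypropyl)-7-methoxybenzofuran-2-yl]-7-methoxy-2,3-dihydrobenzofuran-2-yl]-2-methoxyphenol (CNP0308311.1) | COc1cc([C@H]2Oc3c(OC)cc(-c4cc5cc(CCCO)cc(OC)c5o4)cc3[C@@H]2CO)ccc1O | target

## Step count and least certain steps

Total: 15 steps. Longest linear sequence: 13 steps (1 → 2 → 3 → 5 → 6 → 7 → 8 → 11 → 12 → 13 → 14 → 15 → 16 → 20; steps 1–6, 8–13 and 15). Steps 7 and 14 are side branches.

Step 10 (key step). The most likely failure is insufficient facial discrimination: the auxiliary and the catalyst may not override the intrinsic cis preference of the insertion or may be mismatched, lowering the trans share and the enantiomeric purity of 14. Cyclopropanation or ring expansion of the electron-rich benzyl ring could also take material. The fallback lets the catalyst alone control C2 and corrects C3 thermodynamically; it sets out from 8 and returns at 14. Acid 8 is esterified with TMSCHN2 to the methyl ester F1 and converted by diazo transfer to the methyl aryldiazoacetate F2. Insertion with Rh2(R-PTTL)4 (or its mirror image, whichever sets C2 as S) in toluene at low temperature should give the cis ester F3. DBU in toluene then epimerises C3 to the more stable trans methyl ester F4, and LiAlH4 reduces F4 to 14.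

Step 15. The likely failures are oxidative dimerisation of the electron-rich alkyne at copper, and stalling after the coupling because the electron-rich phenol adds slowly to the triple bond. The fallback separates coupling from ring closure and changes the closing mode; it sets out from 18 and returns at 19. Compound 18 is acetylated (Ac2O, pyridine) to the diacetate F5 and coupled with 16 at room temperature (PdCl2(PPh3)2, CuI, Et3N, THF) to the diarylalkyne diacetate F6. Catalytic K2CO3 in methanol frees the phenol to give 19, which is now isolated and closed to 20 by hydroalkoxylation with (Ph3P)AuNTf2 in CH2Cl2.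

Step 5 (with step 6). The arylacetaldehyde may be lost through enolisation, aldol condensation and air oxidation before it is oxidised, and the acid may slowly cleave the benzyl aryl ether. The fallback is an Arndt–Eistert homologation that avoids the aldehyde; it sets out from 5 and returns at 11. Pinnick oxidation of 5 gives the benzoic acid F7, oxalyl chloride with catalytic DMF gives the acid chloride F8, and TMSCHN2 with Et3N gives the diazoketone F9. Wolff rearrangement of F9 (PhCO2Ag, Et3N, THF, or irradiation) in the presence of 10 traps the ketene as ester 11.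

Step 12. The free phenol and hydroxyl groups may bind copper and palladium while oxidative addition to the electron-rich bromide is slow, so dimerisation of the silylacetylene could outrun coupling. The fallback moves the coupling to the stage where all heteroatoms are masked; it sets out from 13 and returns at 15. Bromide 13 is coupled with ethynyltrimethylsilane under the conditions of step 12 to the silylalkynyl ester F10, and LiAlH4 at 0 °C then reduces the ester and removes the pivalate to give 15.

## Further compounds

F1 | step 10 | methyl 2-[5-bromo-3-methoxy-2-(3-methoxy-4-pivaloyloxybenzyloxy)phenyl]acetate | COC(=O)Cc1cc(Br)cc(OC)c1OCc1ccc(OC(=O)C(C)(C)C)c(OC)c1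
F2 | step 10 | methyl 2-diazo-2-[5-bromo-3-methoxy-2-(3-methoxy-4-pivaloyloxybenzyloxy)phenyl]acetate | COC(=O)C(=[N+]=[N-])c1cc(Br)cc(OC)c1OCc1ccc(OC(=O)C(C)(C)C)c(OC)c1
F3 | step 10 | methyl (2S,3R)-5-bromo-7-methoxy-2-(3-methoxy-4-pivaloyloxyphenyl)-2,3-dihydrobenzofuran-3-carboxylate (cis) | COc1cc([C@H]2Oc3c(OC)cc(Br)cc3[C@H]2C(=O)OC)ccc1OC(=O)C(C)(C)C
F4 | step 10 | methyl (2S,3S)-5-bromo-7-methoxy-2-(3-methoxy-4-pivaloyloxyphenyl)-2,3-dihydrobenzofuran-3-carboxylate (trans) | COc1cc([C@H]2Oc3c(OC)cc(Br)cc3[C@@H]2C(=O)OC)ccc1OC(=O)C(C)(C)C
F5 | step 15 | 4-(3-acetoxypropyl)-2-iodo-6-methoxyphenyl acetate | COc1cc(CCCOC(C)=O)cc(I)c1OC(C)=O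
F6 | step 15 | 2-{[(2S,3R)-2-(4-hydroxy-3-methoxyphenyl)-3-(hydroxymethyl)-7-methoxy-2,3-dihydrobenzofuran-5-yl]ethynyl}-4-(3-acetoxypropyl)-6-methoxyphenyl acetate | COc1cc([C@H]2Oc3c(OC)cc(C#Cc4cc(CCCOC(C)=O)cc(OC)c4OC(C)=O)cc3[C@@H]2CO)ccc1O
F7 | step 5 | 5-bromo-3-methoxy-2-(3-methoxy-4-pivaloyloxybenzyloxy)benzoic acid | COc1cc(Br)cc(C(=O)O)c1OCc1ccc(OC(=O)C(C)(C)C)c(OC)c1
F8 | step 5 | 5-bromo-3-methoxy-2-(3-methoxy-4-pivaloyloxybenzyloxy)benzoyl chloride | COc1cc(Br)cc(C(=O)Cl)c1OCc1ccc(OC(=O)C(C)(C)C)c(OC)c1
F9 | step 5 | 4-{[4-bromo-2-(2-diazoacetyl)-6-methoxyphenoxy]methyl}-2-methoxyphenyl pivalate | COc1cc(Br)cc(C(=O)C=[N+]=[N-])c1OCc1ccc(OC(=O)C(C)(C)C)c(OC)c1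
F10 | step 12 | (S)-1-oxo-1-(pyrrolidin-1-yl)propan-2-yl (2S,3S)-7-methoxy-2-(3-methoxy-4-pivaloyloxyphenyl)-5-[(trimethylsilyl)ethynyl]-2,3-dihydrobenzofuran-3-carboxylate | COc1cc([C@H]2Oc3c(OC)cc(C#C[Si](C)(C)C)cc3[C@@H]2C(=O)O[C@@H](C)C(=O)N4CCCC4)ccc1OC(=O)C(C)(C)C
A1 | alternative 1 | (2S,3R)-2-[4-(tert-butyldimethylsilyloxy)-3-methoxyphenyl]-3-(tert-butyldimethylsilyloxymethyl)-5-{5-[3-(tert-butyldimethylsilyloxy)propyl]-7-methoxybenzofuran-2-yl}-2,3-dihydrobenzofuran-7-ol | COc1cc([C@H]2Oc3c(O)cc(-c4cc5cc(CCCO[Si](C)(C)C(C)(C)C)cc(OC)c5o4)cc3[C@@H]2CO[Si](C)(C)C(C)(C)C)ccc1O[Si](C)(C)C(C)(C)C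
A2 | alternative 1 | ethynyl ether of (1S,2R)-1-[4-(tert-butyldimethylsilyloxy)-3-methoxyphenyl]-3-(tert-butyldimethylsilyloxy)-2-{4-[5-(3-(tert-butyldimethylsilyloxy)propyl)-7-methoxybenzofuran-2-yl]furan-2-yl}propan-1-ol | COc1cc([C@@H](OC#C)[C@@H](CO[Si](C)(C)C(C)(C)C)c2cc(-c3cc4cc(CCCO[Si](C)(C)C(C)(C)C)cc(OC)c4o3)co2)ccc1O[Si](C)(C)C(C)(C)C
A3 | alternative 2 | (2S,3R)-5-bromo-7-methoxy-2-(3-methoxy-4-pivaloyloxyphenyl)-3-(nitromethyl)-2,3-dihydrobenzofuran (trans) | COc1cc([C@H]2Oc3c(OC)cc(Br)cc3[C@@H]2C[N+](=O)[O-])ccc1OC(=O)C(C)(C)C
A4 | alternative 2 | (E)-4-bromo-2-methoxy-6-(2-nitrovinyl)phenol | COc1cc(Br)cc(/C=C/[N+](=O)[O-])c1O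
A5 | alternative 2 | trans-1-(3-methoxy-4-pivaloyloxybenzyl)-2,5-dimethylthiolan-1-ium bromide (one possible chiral sulfonium salt; a single enantiomer, drawn without showing its hand) | CC1CCC(C)[S+]1Cc1ccc(OC(=O)C(C)(C)C)c(OC)c1.[Br-]
A6 | alternative 3 | (2S,3R)-5-bromo-2-(4-hydroxy-3-methoxyphenyl)-3-(hydroxymethyl)-7-methoxy-2,3-dihydrobenzofuran (identical with 14) | COc1cc([C@H]2Oc3c(OC)cc(Br)cc3[C@@H]2CO)ccc1O
A7 | alternative 3 | (3R)-3-(5-bromo-2-hydroxy-3-methoxyphenyl)-4-hydroxy-2-(4-hydroxy-3-methoxyphenyl)butanoic acid (either C2 epimer, used as its carboxylate) | COc1cc(C(C(=O)O)[C@@H](CO)c2cc(Br)cc(OC)c2O)ccc1O
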